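**Retrosynthetic overview**
- Target 26 is a 19-membered ring: ring A (catechol) –O– ring B (para-phenylene) –CH2CH2– ring C (catechol) –O– ring D (meta-phenylene) –CH2CH2– ring A. The four phenols come from methyl ethers (BBr3) and both ethano bridges from stilbenes (hydrogenation).
- The macrocycle is opened at the ring D–CH=CH–ring A bond (intramolecular Wittig) and then at the ring B–CH=CH–ring C bond (Wittig of a ring A–B phosphonium salt with a ring C–D aldehyde made by Ullmann etherification).
- The strategy rests on ring B: its only substituents are the ether oxygen to ring A on C1 and the benzylic bridge carbon on C4, para to it. Ring B is therefore built, not coupled: the ethynyl ether of the ring A phenol adds across C3/C6 of methyl coumalate and CO2 is lost, which leaves the oxygen para to the ester carbon.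
- Ring order: rings A, C and D are bought as arenes, ring B is formed in step 4, and the macrocycle is closed in step 13.

Key step: step 4

Remark: the target has no stereocentre; both stilbene intermediates are carried as E/Z mixtures because each alkene is hydrogenated afterwards.

**Route**

Step 1
Reactants: 1 3-hydroxy-4,5-dimethoxybenzaldehyde
Product: 2 5-(1,3-dioxolan-2-yl)-2,3-dimethoxyphenol
Conditions: ethylene glycol, p-TsOH (cat.), toluene, reflux, Dean–Stark; NaHCO3 work-up
Reagents that add atoms: ethylene glycol, OCCO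
Why: Acid-catalysed acetalisation with azeotropic removal of water masks the aldehyde against n-BuLi and the later ylide chemistry, while the phenol stays free.

Step 2
Reactants: 2 5-(1,3-dioxolan-2-yl)-2,3-dimethoxyphenol; 3 trichloroethylene
Product: 5 2-[3-[(E)-1,2-dichloroethenoxy]-4,5-dimethoxyphenyl]-1,3-dioxolane, via dichloroacetylene 4 (not isolated)
Conditions: K2CO3, DMF, 70 °C
Reagents that add atoms: none
Why: K2CO3 dehydrochlorinates trichloroethylene to dichloroacetylene, to which the phenoxide adds with anti protonation (the established route to aryl (E)-1,2-dichlorovinyl ethers); the hindered phenoxide only has to reach a linear sp carbon and the acetal is inert to base.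

Step 3
Reactants: 5 2-[3-[(E)-1,2-dichloroethenoxy]-4,5-dimethoxyphenyl]-1,3-dioxolane
Product: 8 2-[3-(ethynyloxy)-4,5-dimethoxyphenyl]-1,3-dioxolane, via chloroethynyl ether 6 (not isolated), via lithium acetylide 7 (not isolated)
Conditions: n-BuLi (2.3 equiv), THF, −78 °C; then H2O, −78 → 0 °C; cold extraction into toluene, no chromatography, used at once
Reagents that add atoms: none
Why: n-BuLi first eliminates HCl to the chloroalkynyl ether and a second equivalent effects lithium–chlorine exchange, so that protonation of the acetylide gives the terminal ynol ether (the dichlorovinyl ether route to ynol ethers); the dioxolane and the methyl ethers are inert at −78 °C.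

Step 4
Reactants: 8 2-[3-(ethynyloxy)-4,5-dimethoxyphenyl]-1,3-dioxolane; 9 methyl coumalate
Product: 11 methyl 4-[5-(1,3-dioxolan-2-yl)-2,3-dimethoxyphenoxy]benzoate, via bridged lactone 10 (not isolated)
Conditions: methyl coumalate (1.5 equiv), BHT (cat.), toluene, 100 °C, sealed tube
Reagents that add atoms: none
Why: Proposed new method: the electron-poor diene of methyl coumalate (C3=C4–C5=C6) should undergo an inverse-electron-demand [4+2] cycloaddition with the oxygen-activated alkyne of 8, concerted but asynchronous with the bond from C6 to the terminal alkyne carbon leading, and the bridged lactone 10 should then expel CO2 by retro-[4+2]; the closest known reaction type is the cycloaddition–decarboxylation of methyl coumalate with enol ethers, ketene acetals and ynamines to para-substituted benzoates, here extended to an aryl ethynyl ether. Ring B is closed as a six-membered carbocycle by this intermolecular [4+2] annulation (two C–C bonds, C6–CH and C3–C(OAr)) and becomes aromatic when the O1–C2 bridge leaves. No stereocentre remains, because the two bridgehead centres of 10 are erased by the extrusion. The step needs regioselectivity, and polarity should secure it: the nucleophilic terminal carbon of the ynol ether (beta to oxygen) pairs with the most electrophilic pyrone carbon C6 (beta to the ester and vinylogous to the lactone carbonyl), which puts the aryloxy carbon on C3 and hence para to the ester. An aryl ynol ether has no retro-ene pathway to a ketene, unlike alkyl ynol ethers, so it should tolerate the temperature, and the acetal is inert under these neutral conditions.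

Step 5
Reactants: 11 methyl 4-[5-(1,3-dioxolan-2-yl)-2,3-dimethoxyphenoxy]benzoate
Product: 12 [4-[5-(1,3-dioxolan-2-yl)-2,3-dimethoxyphenoxy]phenyl]methanol
Conditions: LiAlH4, THF, 0 °C; NaOH/H2O work-up
Reagents that add atoms: none
Why: Hydride reduction of the ester to the benzylic alcohol; acetal, diaryl ether and methyl ethers are inert and the work-up is kept basic.

Step 6
Reactants: 12 [4-[5-(1,3-dioxolan-2-yl)-2,3-dimethoxyphenoxy]phenyl]methanol
Product: 13 2-[3-[4-(bromomethyl)phenoxy]-4,5-dimethoxyphenyl]-1,3-dioxolane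
Conditions: CBr4, PPh3, 2,6-lutidine (0.2 equiv), CH2Cl2, 0 °C
Reagents that add atoms: carbon tetrabromide, BrC(Br)(Br)Br
Why: Appel bromination runs under essentially neutral conditions, and the lutidine buffer keeps traces of HBr away from the dioxolane.

Step 7
Reactants: 13 2-[3-[4-(bromomethyl)phenoxy]-4,5-dimethoxyphenyl]-1,3-dioxolane
Product: 14 [4-[5-(1,3-dioxolan-2-yl)-2,3-dimethoxyphenoxy]phenyl]methyl-triphenylphosphonium bromide
Conditions: PPh3, toluene, 90 °C; salt collected by filtration
Reagents that add atoms: triphenylphosphine, c1ccc(cc1)P(c1ccccc1)c1ccccc1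
Why: SN2 quaternisation of a benzylic bromide by PPh3 under neutral conditions that leave the acetal untouched.

Step 8
Reactants: 1 3-hydroxy-4,5-dimethoxybenzaldehyde; 15 methyl 3-iodobenzoate
Product: 16 methyl 3-(5-formyl-2,3-dimethoxyphenoxy)benzoate
Conditions: CuI (10 mol %), N,N-dimethylglycine hydrochloride (30 mol %), Cs2CO3, 1,4-dioxane, 90 °C
Reagents that add atoms: none
Why: Ligand-accelerated Ullmann diaryl ether synthesis tolerates ortho-methoxy phenols, the non-enolisable aldehyde and the methyl ester under anhydrous carbonate conditions.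

Step 9
Reactants: 14 [4-[5-(1,3-dioxolan-2-yl)-2,3-dimethoxyphenoxy]phenyl]methyl-triphenylphosphonium bromide; 16 methyl 3-(5-formyl-2,3-dimethoxyphenoxy)benzoate
Product: 18 methyl 3-[5-[2-[4-[5-(1,3-dioxolan-2-yl)-2,3-dimethoxyphenoxy]phenyl]ethenyl]-2,3-dimethoxyphenoxy]benzoate (E/Z mixture), via phosphonium ylide 17 (not isolated)
Conditions: K2CO3, 18-crown-6 (cat.), CH2Cl2, reflux
Reagents that add atoms: none
Why: Wittig olefination under solid–liquid phase transfer; the semi-stabilised benzyl ylide attacks the aldehyde and not the ester, and the alkene geometry is irrelevant because the alkene is reduced next.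

Step 10
Reactants: 18 methyl 3-[5-[2-[4-[5-(1,3-dioxolan-2-yl)-2,3-dimethoxyphenoxy]phenyl]ethenyl]-2,3-dimethoxyphenoxy]benzoate (E/Z mixture)
Product: 19 methyl 3-[5-[2-[4-[5-(1,3-dioxolan-2-yl)-2,3-dimethoxyphenoxy]phenyl]ethyl]-2,3-dimethoxyphenoxy]benzoate
Conditions: H2 (1 atm), 10% Pd/C, EtOAc, Et3N (1%), rt
Reagents that add atoms: none
Why: Heterogeneous hydrogenation of the stilbene gives the flexible bibenzyl needed for ring closure; the amine additive suppresses hydrogenolysis or hydrolysis of the benzylic acetal.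

Step 11
Reactants: 19 methyl 3-[5-[2-[4-[5-(1,3-dioxolan-2-yl)-2,3-dimethoxyphenoxy]phenyl]ethyl]-2,3-dimethoxyphenoxy]benzoate
Product: 20 [3-[5-[2-[4-[5-(1,3-dioxolan-2-yl)-2,3-dimethoxyphenoxy]phenyl]ethyl]-2,3-dimethoxyphenoxy]phenyl]methanol
Conditions: LiAlH4, THF, 0 °C; NaOH/H2O work-up
Reagents that add atoms: none
Why: Hydride reduction of the ring D ester to the benzylic alcohol with the acetal left intact.

Step 12
Reactants: 20 [3-[5-[2-[4-[5-(1,3-dioxolan-2-yl)-2,3-dimethoxyphenoxy]phenyl]ethyl]-2,3-dimethoxyphenoxy]phenyl]methanol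
Product: 22 [3-[5-[2-[4-(5-formyl-2,3-dimethoxyphenoxy)phenyl]ethyl]-2,3-dimethoxyphenoxy]phenyl]methyl-triphenylphosphonium bromide, via dioxolane phosphonium bromide 21 (not isolated)
Conditions: PPh3·HBr (1.05 equiv), MeCN, reflux; then 1 M aq. HBr, THF, rt
Reagents that add atoms: triphenylphosphine hydrobromide, [Br-].c1ccc(cc1)[PH+](c1ccccc1)c1ccccc1; water, O
Why: PPh3·HBr converts benzylic alcohols directly into benzyl phosphonium bromides, and the acid with the water set free (completed by the aqueous acid) hydrolyses the dioxolane, so the aldehyde and the ylide precursor are unveiled together.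

Step 13
Reactants: 22 [3-[5-[2-[4-(5-formyl-2,3-dimethoxyphenoxy)phenyl]ethyl]-2,3-dimethoxyphenoxy]phenyl]methyl-triphenylphosphonium bromide
Product: 24 macrocyclic stilbene tetramethyl ether (E/Z mixture), via ylide aldehyde 23 (not isolated)
Conditions: slow addition (syringe pump, 12 h) of 22 in CH2Cl2 to NaOMe (5 equiv) in CH2Cl2/MeOH, rt, final concentration about 1 mM
Reagents that add atoms: none
Why: Intramolecular Wittig olefination under high dilution closes the 19-membered ring between ring D and ring A, the flexible bibenzyl and the two diaryl ether hinges allowing the ylide to reach the aldehyde.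

Step 14
Reactants: 24 macrocyclic stilbene tetramethyl ether (E/Z mixture)
Product: 25 tetra-O-methyl ether of the target
Conditions: H2 (1 atm), 10% Pd/C, EtOAc/THF, rt
Reagents that add atoms: none
Why: Catalytic hydrogenation saturates the remaining stilbene alkene, whichever its geometry; the diaryl ethers are inert.

Step 15
Reactants: 25 tetra-O-methyl ether of the target
Product: 26 CNP0511668.0
Conditions: BBr3 (8 equiv), CH2Cl2, −78 °C → rt; then H2O
Reagents that add atoms: none
Why: Lewis-acid cleavage of the four aryl methyl ethers by BBr3 leaves the diaryl ethers and the bibenzyl bridges intact and frees both catechols.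

**Compound list**
1 | 3-hydroxy-4,5-dimethoxybenzaldehyde | COc1cc(C=O)cc(O)c1OC | starting material
2 | 5-(1,3-dioxolan-2-yl)-2,3-dimethoxyphenol | COc1cc(C2OCCO2)cc(O)c1OC | intermediate
3 | trichloroethylene | ClC=C(Cl)Cl | starting material
4 | dichloroacetylene (not isolated) | ClC#CCl | intermediate
5 | 2-[3-[(E)-1,2-dichloroethenoxy]-4,5-dimethoxyphenyl]-1,3-dioxolane | COc1cc(C2OCCO2)cc(O/C(Cl)=C\Cl)c1OC | intermediate
6 | 2-[3-(chloroethynyloxy)-4,5-dimethoxyphenyl]-1,3-dioxolane (not isolated) | COc1cc(C2OCCO2)cc(OC#CCl)c1OC | intermediate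
7 | lithium [5-(1,3-dioxolan-2-yl)-2,3-dimethoxyphenoxy]acetylide (not isolated) | COc1cc(C2OCCO2)cc(OC#C[Li])c1OC | intermediate
8 | 2-[3-(ethynyloxy)-4,5-dimethoxyphenyl]-1,3-dioxolane | COc1cc(C2OCCO2)cc(OC#C)c1OC | intermediate
9 | methyl coumalate (methyl 2-oxo-2H-pyran-5-carboxylate) | COC(=O)C1=COC(=O)C=C1 | starting material
10 | methyl 8-[5-(1,3-dioxolan-2-yl)-2,3-dimethoxyphenoxy]-3-oxo-2-oxabicyclo[2.2.2]octa-5,7-diene-6-carboxylate (racemic, not isolated) | COC(=O)C1=CC2C(=O)OC1C=C2Oc1cc(C3OCCO3)cc(OC)c1OC | intermediate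
11 | methyl 4-[5-(1,3-dioxolan-2-yl)-2,3-dimethoxyphenoxy]benzoate | COC(=O)c1ccc(Oc2cc(C3OCCO3)cc(OC)c2OC)cc1 | intermediate
12 | [4-[5-(1,3-dioxolan-2-yl)-2,3-dimethoxyphenoxy]phenyl]methanol | OCc1ccc(Oc2cc(C3OCCO3)cc(OC)c2OC)cc1 | intermediate
13 | 2-[3-[4-(bromomethyl)phenoxy]-4,5-dimethoxyphenyl]-1,3-dioxolane | BrCc1ccc(Oc2cc(C3OCCO3)cc(OC)c2OC)cc1 | intermediate
14 | [4-[5-(1,3-dioxolan-2-yl)-2,3-dimethoxyphenoxy]phenyl]methyl-triphenylphosphonium bromide | [Br-].COc1cc(C2OCCO2)cc(Oc2ccc(C[P+](c3ccccc3)(c3ccccc3)c3ccccc3)cc2)c1OC | intermediate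
15 | methyl 3-iodobenzoate | COC(=O)c1cccc(I)c1 | starting material
16 | methyl 3-(5-formyl-2,3-dimethoxyphenoxy)benzoate | COC(=O)c1cccc(Oc2cc(C=O)cc(OC)c2OC)c1 | intermediate
17 | phosphonium ylide of 14 (not isolated) | COc1cc(C2OCCO2)cc(Oc2ccc(C=P(c3ccccc3)(c3ccccc3)c3ccccc3)cc2)c1OC | intermediate
18 | methyl 3-[5-[2-[4-[5-(1,3-dioxolan-2-yl)-2,3-dimethoxyphenoxy]phenyl]ethenyl]-2,3-dimethoxyphenoxy]benzoate (E/Z mixture) | COC(=O)c1cccc(Oc2cc(C=Cc3ccc(Oc4cc(C5OCCO5)cc(OC)c4OC)cc3)cc(OC)c2OC)c1 | intermediate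
19 | methyl 3-[5-[2-[4-[5-(1,3-dioxolan-2-yl)-2,3-dimethoxyphenoxy]phenyl]ethyl]-2,3-dimethoxyphenoxy]benzoate | COC(=O)c1cccc(Oc2cc(CCc3ccc(Oc4cc(C5OCCO5)cc(OC)c4OC)cc3)cc(OC)c2OC)c1 | intermediate
20 | [3-[5-[2-[4-[5-(1,3-dioxolan-2-yl)-2,3-dimethoxyphenoxy]phenyl]ethyl]-2,3-dimethoxyphenoxy]phenyl]methanol | OCc1cccc(Oc2cc(CCc3ccc(Oc4cc(C5OCCO5)cc(OC)c4OC)cc3)cc(OC)c2OC)c1 | intermediate
21 | [3-[5-[2-[4-[5-(1,3-dioxolan-2-yl)-2,3-dimethoxyphenoxy]phenyl]ethyl]-2,3-dimethoxyphenoxy]phenyl]methyl-triphenylphosphonium bromide (not isolated) | [Br-].COc1cc(C2OCCO2)cc(Oc2ccc(CCc3cc(OC)c(OC)c(Oc4cccc(C[P+](c5ccccc5)(c5ccccc5)c5ccccc5)c4)c3)cc2)c1OC | intermediate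
22 | [3-[5-[2-[4-(5-formyl-2,3-dimethoxyphenoxy)phenyl]ethyl]-2,3-dimethoxyphenoxy]phenyl]methyl-triphenylphosphonium bromide | [Br-].O=Cc1cc(OC)c(OC)c(Oc2ccc(CCc3cc(OC)c(OC)c(Oc4cccc(C[P+](c5ccccc5)(c5ccccc5)c5ccccc5)c4)c3)cc2)c1 | intermediate
23 | phosphonium ylide of 22 bearing the free ring A aldehyde (not isolated) | O=Cc1cc(OC)c(OC)c(Oc2ccc(CCc3cc(OC)c(OC)c(Oc4cccc(C=P(c5ccccc5)(c5ccccc5)c5ccccc5)c4)c3)cc2)c1 | intermediate
24 | macrocyclic stilbene tetramethyl ether (E/Z mixture): compound 25 with CH=CH in place of the CH2CH2 bridge between ring D and ring A | COc1cc2cc(c1OC)Oc1ccc(cc1)CCc1cc(OC)c(OC)c(c1)Oc1cccc(c1)C=C2 | intermediate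
25 | tetra-O-methyl ether of the target (4,5-dimethoxy pattern on ring A and on ring C) | COc1cc2cc(c1OC)Oc1ccc(cc1)CCc1cc(OC)c(OC)c(c1)Oc1cccc(c1)CC2 | intermediate
26 | CNP0511668.0, macrocyclic bis(bibenzyl) tetraphenol | Oc1cc2cc(c1O)Oc1ccc(cc1)CCc1cc(O)c(O)c(c1)Oc1cccc(c1)CC2 | target

**Step count**
Total: 15 steps. Longest linear sequence: 14 steps (steps 1–7 and 9–15, from compound 1); step 8 is the one-step side branch.

**Steps most likely to fail**

Step 4. The aryloxyalkyne may be too weak a donor for the pyrone, so that thermal oligomerisation of the ynol ether or dimerisation of methyl coumalate outruns the cycloaddition. Fallback by known chemistry, setting out from 2: nucleophilic aromatic substitution of 4-fluorobenzaldehyde by the phenoxide of 2 (K2CO3, DMF, 120 °C) should give 4-[5-(1,3-dioxolan-2-yl)-2,3-dimethoxyphenoxy]benzaldehyde F1. Reduction of F1 with NaBH4 in MeOH at 0 °C returns to the route at 12. Ring B is then bought instead of built.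

Step 3. The terminal aryl ethynyl ether may hydrate to the aryl acetate or oligomerise during the aqueous quench and concentration. Fallback setting out from 7: the acetylide is silylated in the flask with Me3SiCl to give the more robust 2-[3,4-dimethoxy-5-[(trimethylsilyl)ethynyloxy]phenyl]-1,3-dioxolane F2. Heating F2 with 9 in toluene at 110–130 °C should pass through the silylated bridged lactone F3 and, after loss of CO2, give methyl 4-[5-(1,3-dioxolan-2-yl)-2,3-dimethoxyphenoxy]-3-(trimethylsilyl)benzoate F4. Base-catalysed protodesilylation of F4 (KOSiMe3, 5 mol %, wet DMSO, 50 °C) comes back to the route at 11. The silicon-bearing alkyne carbon is still the nucleophilic terminus, so the para relationship of oxygen and ester should be kept; the cycloaddition of a silyl ynol ether is itself unproven.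

Step 13. Intermolecular olefination may compete with ring closure and give linear oligomers and the cyclic dimer. Fallback setting out from 20: oxidation with MnO2 in CH2Cl2 should give 3-[5-[2-[4-[5-(1,3-dioxolan-2-yl)-2,3-dimethoxyphenoxy]phenyl]ethyl]-2,3-dimethoxyphenoxy]benzaldehyde F5. Hydrolysis of F5 with 1 M HCl in THF should give the dialdehyde 3-[5-[2-[4-(5-formyl-2,3-dimethoxyphenoxy)phenyl]ethyl]-2,3-dimethoxyphenoxy]benzaldehyde F6. McMurry coupling of F6 on low-valent titanium (TiCl4, Zn, pyridine, THF, reflux, slow addition) closes the same C=C bond and comes back to the route at 24. The titanium surface templates the two carbonyl groups, so this closure depends less on dilution than the ylide route.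

Further compounds
F1 | step 4 | 4-[5-(1,3-dioxolan-2-yl)-2,3-dimethoxyphenoxy]benzaldehyde | O=Cc1ccc(Oc2cc(C3OCCO3)cc(OC)c2OC)cc1
F2 | step 3 | 2-[3,4-dimethoxy-5-[(trimethylsilyl)ethynyloxy]phenyl]-1,3-dioxolane | COc1cc(C2OCCO2)cc(OC#C[Si](C)(C)C)c1OC
F3 | step 3 | methyl 8-[5-(1,3-dioxolan-2-yl)-2,3-dimethoxyphenoxy]-3-oxo-7-(trimethylsilyl)-2-oxabicyclo[2.2.2]octa-5,7-diene-6-carboxylate (racemic, transient) | COC(=O)C1=CC2C(=O)OC1C(=C2Oc1cc(C3OCCO3)cc(OC)c1OC)[Si](C)(C)C
F4 | step 3 | methyl 4-[5-(1,3-dioxolan-2-yl)-2,3-dimethoxyphenoxy]-3-(trimethylsilyl)benzoate | COC(=O)c1ccc(Oc2cc(C3OCCO3)cc(OC)c2OC)c([Si](C)(C)C)c1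
F5 | step 13 | 3-[5-[2-[4-[5-(1,3-dioxolan-2-yl)-2,3-dimethoxyphenoxy]phenyl]ethyl]-2,3-dimethoxyphenoxy]benzaldehyde | O=Cc1cccc(Oc2cc(CCc3ccc(Oc4cc(C5OCCO5)cc(OC)c4OC)cc3)cc(OC)c2OC)c1
F6 | step 13 | 3-[5-[2-[4-(5-formyl-2,3-dimethoxyphenoxy)phenyl]ethyl]-2,3-dimethoxyphenoxy]benzaldehyde | O=Cc1cccc(Oc2cc(CCc3ccc(Oc4cc(C=O)cc(OC)c4OC)cc3)cc(OC)c2OC)c1
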